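**Retrosynthetic overview**
1. Target 13 comes from 12 by C-prenylation at C-5, between the two phenols; 12 comes from 11 by loss of two MOM groups.
2. Key disconnection: the CH2–C(=O) bond of the propan-1-one chain. In precursor 8 the 3-(4-methoxyphenyl)propanoyl half sits as an ester on the phenol oxygen next to the ring-A carboxyl carbon. Its ester enolate attacks the neighbouring methyl ester, giving a temporary 4-hydroxycoumarin ring whose C-2 is then extruded as CO2.
3. Enabling feature: O-1 of the dihydrobenzofuran sits on C-7a, between C-7 (carries the ketone carbon) and C-3a (carries the C-3 methylene of the five-membered ring). This one oxygen serves first as the tether for the C–C bond and then, once the lactone is opened, as the nucleophile that closes O-1–C-2 onto an (R)-epoxide.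
4. Precursor 8 comes from methyl 2,4,6-trihydroxybenzoate 1: bis-MOM protection leaves the hydrogen-bonded OH free; O-allylation, Claisen rearrangement and cross-metathesis put a prenyl group ortho to it; acylation with acid chloride 6; Shi epoxidation sets the only stereocentre.
5. Ring order: ring A and the anisole ring are bought; the temporary pyranone ring is formed and destroyed in step 7; the dihydrofuran ring is formed in step 7.

Key step: step 7

Assumption: the D-fructose-derived Shi ketone is taken to give the (R)-epoxide of the ArCH2–CH=CMe2 unit, as the spiro transition-state model predicts for trisubstituted alkenes; if the sense were opposite, the enantiomeric ketone would be used.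

**Route**

Step 1
Reactants: 1 methyl 2,4,6-trihydroxybenzoate
Product: 2 methyl 2-hydroxy-4,6-bis(methoxymethoxy)benzoate
Conditions: MOMCl (2.3 equiv), iPr2NEt, CH2Cl2, 0 °C → rt
Reagents that add atoms: chloromethyl methyl ether (MOMCl), COCCl
Why: Phenol O-alkylation (MOM ether formation) should stop after the 4-OH and one of the two equivalent ortho OH groups, because the last OH is held in a hydrogen bond to the ester carbonyl; this free OH is the oxygen that later becomes O-1 of the dihydrofuran.

Step 2
Reactants: 2 methyl 2-hydroxy-4,6-bis(methoxymethoxy)benzoate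
Product: 3 methyl 2-(allyloxy)-4,6-bis(methoxymethoxy)benzoate
Conditions: allyl bromide, K2CO3, DMF, 60 °C
Reagents that add atoms: allyl bromide, C=CCBr
Why: Williamson ether synthesis on the only free phenol with a reactive allylic halide in a dipolar aprotic solvent should give the O-allyl ether.

Step 3
Reactants: 3 methyl 2-(allyloxy)-4,6-bis(methoxymethoxy)benzoate
Product: 4 methyl 3-allyl-2-hydroxy-4,6-bis(methoxymethoxy)benzoate
Conditions: N,N-diethylaniline, 190 °C
Reagents that add atoms: none
Why: Aromatic Claisen rearrangement ([3,3]-sigmatropic shift) should deliver the allyl group to C-3, the only free ortho position of the ether oxygen (C-1 carries the ester), and restore the phenol next to the new side chain.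

Step 4
Reactants: 4 methyl 3-allyl-2-hydroxy-4,6-bis(methoxymethoxy)benzoate
Product: 5 methyl 2-hydroxy-4,6-bis(methoxymethoxy)-3-(3-methylbut-2-en-1-yl)benzoate
Conditions: Grubbs second-generation catalyst (5 mol %), 2-methylbut-2-ene (excess), CH2Cl2, 40 °C
Reagents that add atoms: 2-methylbut-2-ene, CC=C(C)C
Why: Olefin cross-metathesis of the terminal allyl group with excess 2-methylbut-2-ene should give the prenyl group, driven by loss of propene and tolerant of the hydrogen-bonded phenol.

Step 5
Reactants: 5 methyl 2-hydroxy-4,6-bis(methoxymethoxy)-3-(3-methylbut-2-en-1-yl)benzoate, 6 3-(4-methoxyphenyl)propanoyl chloride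
Product: 7 methyl 2-{[3-(4-methoxyphenyl)propanoyl]oxy}-4,6-bis(methoxymethoxy)-3-(3-methylbut-2-en-1-yl)benzoate
Conditions: Et3N, DMAP (cat.), CH2Cl2, 0 °C → rt
Reagents that add atoms: none
Why: DMAP-catalysed O-acylation of the phenol with the acid chloride (nucleophilic acyl substitution) should attach the second half as an aryl ester and place its α-CH2 next to the methyl ester carbon.

Step 6
Reactants: 7 methyl 2-{[3-(4-methoxyphenyl)propanoyl]oxy}-4,6-bis(methoxymethoxy)-3-(3-methylbut-2-en-1-yl)benzoate
Product: 8 methyl 3-{[(2R)-3,3-dimethyloxiran-2-yl]methyl}-2-{[3-(4-methoxyphenyl)propanoyl]oxy}-4,6-bis(methoxymethoxy)benzoate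
Conditions: D-fructose-derived Shi ketone (30 mol %), Oxone, K2CO3, Bu4NHSO4, MeCN/DMM/aq. Na2B4O7–EDTA buffer, 0 °C
Reagents that add atoms: Oxone (potassium peroxymonosulfate), [K+].[O-]S(=O)(=O)OO
Why: Shi asymmetric epoxidation, in which the chiral dioxirane transfers oxygen to one face of the trisubstituted alkene through a spiro transition state, should give the (R)-epoxide; the catalyst controls the new stereocentre and the prenyl group is the only electron-rich alkene present.

Step 7
Reactants: 8 methyl 3-{[(2R)-3,3-dimethyloxiran-2-yl]methyl}-2-{[3-(4-methoxyphenyl)propanoyl]oxy}-4,6-bis(methoxymethoxy)benzoate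
Product: 11 1-[(2S)-2-(2-hydroxypropan-2-yl)-4,6-bis(methoxymethoxy)-2,3-dihydro-1-benzofuran-7-yl]-3-(4-methoxyphenyl)propan-1-one, via 4-hydroxycoumarin lithium salt 9 (not isolated), via dihydrobenzofuran keto acid 10 (not isolated)
Conditions: LiHMDS (2.2 equiv), THF, −78 → 0 °C; then 1 M aq. KOH, EtOH, 80 °C; then 1 M HCl to pH 4–5, 40 °C
Reagents that add atoms: none
Why: LiHMDS deprotonates the CH2 next to the aryl-ester carbonyl, and the ester enolate attacks the neighbouring methyl ester carbon in a 6-exo-trig Dieckmann-type (intramolecular Claisen) condensation that forms the CH2–C(=O) bond and, after loss of methoxide and enolisation, the lithium salt of 4-hydroxycoumarin 9. Dilute hydroxide then opens the lactone at C-2, and the phenoxide set free closes the dihydrofuran ring 5-exo-tet onto the secondary epoxide carbon, which makes the ring opening irreversible and leaves the tertiary alcohol. Mild acidification lets β-keto acid 10 lose CO2, so the tether carbonyl is extruded and ketone 11 remains. The closest known reaction types are the base-induced cyclisation of methyl O-acylsalicylates to 3-substituted 4-hydroxycoumarins, the alkaline cleavage of such coumarins to o-hydroxyaryl alkyl ketones, and the base-mediated 5-exo cyclisation of o-(2,3-epoxy-3-methylbutyl)phenols. The new stereocentre C-2 of the dihydrofuran is controlled by the (R)-epoxide of 8, since backside attack inverts this carbon and should give (S). The step needs ring closure through the correct oxygen (secured because O-4 and O-6 stay as MOM ethers and only the tether oxygen is liberated), 5-exo rather than 6-endo opening (secured by the basic medium, which directs attack to the less substituted carbon), and ketonic rather than acid cleavage of the coumarin (favoured by dilute alkali).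

Step 8
Reactants: 11 1-[(2S)-2-(2-hydroxypropan-2-yl)-4,6-bis(methoxymethoxy)-2,3-dihydro-1-benzofuran-7-yl]-3-(4-methoxyphenyl)propan-1-one
Product: 12 1-[(2S)-4,6-dihydroxy-2-(2-hydroxypropan-2-yl)-2,3-dihydro-1-benzofuran-7-yl]-3-(4-methoxyphenyl)propan-1-one
Conditions: 3 M aq. HCl/MeOH (1:4), 45 °C
Reagents that add atoms: none
Why: Acid-catalysed acetal cleavage (transacetalisation to dimethoxymethane in methanol) should remove both aryl MOM ethers under conditions that the ketone, the dihydrofuran and the tertiary alcohol tolerate.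

Step 9
Reactants: 12 1-[(2S)-4,6-dihydroxy-2-(2-hydroxypropan-2-yl)-2,3-dihydro-1-benzofuran-7-yl]-3-(4-methoxyphenyl)propan-1-one
Product: 13 1-[(2S)-4,6-dihydroxy-2-(2-hydroxypropan-2-yl)-5-(3-methylbut-2-en-1-yl)-2,3-dihydro-1-benzofuran-7-yl]-3-(4-methoxyphenyl)propan-1-one
Conditions: prenyl bromide (1.05 equiv), 10 % aq. KOH, 0 °C → rt
Reagents that add atoms: prenyl bromide (1-bromo-3-methylbut-2-ene), CC(C)=CCBr
Why: C-alkylation of the ambident phenoxide of a phloroglucinol-type ring in a protic medium (which disfavours O-alkylation) should place the prenyl group on C-5, the only free ring carbon, flanked by both phenoxide oxygens.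

**Compound list**
1 | methyl 2,4,6-trihydroxybenzoate | COC(=O)c1c(O)cc(O)cc1O | starting material
2 | methyl 2-hydroxy-4,6-bis(methoxymethoxy)benzoate | COC(=O)c1c(O)cc(OCOC)cc1OCOC | intermediate
3 | methyl 2-(allyloxy)-4,6-bis(methoxymethoxy)benzoate | COC(=O)c1c(OCC=C)cc(OCOC)cc1OCOC | intermediate
4 | methyl 3-allyl-2-hydroxy-4,6-bis(methoxymethoxy)benzoate | COC(=O)c1c(O)c(CC=C)c(OCOC)cc1OCOC | intermediate
5 | methyl 2-hydroxy-4,6-bis(methoxymethoxy)-3-(3-methylbut-2-en-1-yl)benzoate | COC(=O)c1c(O)c(CC=C(C)C)c(OCOC)cc1OCOC | intermediate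
6 | 3-(4-methoxyphenyl)propanoyl chloride | COc1ccc(CCC(Cl)=O)cc1 | starting material
7 | methyl 2-{[3-(4-methoxyphenyl)propanoyl]oxy}-4,6-bis(methoxymethoxy)-3-(3-methylbut-2-en-1-yl)benzoate | COC(=O)c1c(OC(=O)CCc2ccc(OC)cc2)c(CC=C(C)C)c(OCOC)cc1OCOC | intermediate
8 | methyl 3-{[(2R)-3,3-dimethyloxiran-2-yl]methyl}-2-{[3-(4-methoxyphenyl)propanoyl]oxy}-4,6-bis(methoxymethoxy)benzoate | COC(=O)c1c(OC(=O)CCc2ccc(OC)cc2)c(C[C@H]2OC2(C)C)c(OCOC)cc1OCOC | intermediate
9 | 8-{[(2R)-3,3-dimethyloxiran-2-yl]methyl}-4-hydroxy-3-(4-methoxybenzyl)-5,7-bis(methoxymethoxy)-2H-chromen-2-one (formed as its lithium salt) | COc1ccc(CC2=C(O)c3c(OCOC)cc(OCOC)c(C[C@H]4OC4(C)C)c3OC2=O)cc1 | intermediate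
10 | 3-[(2S)-2-(2-hydroxypropan-2-yl)-4,6-bis(methoxymethoxy)-2,3-dihydro-1-benzofuran-7-yl]-2-(4-methoxybenzyl)-3-oxopropanoic acid (both epimers at C-2 of the acid; formed as its potassium salt) | COc1ccc(CC(C(O)=O)C(=O)c2c(OCOC)cc(OCOC)c3c2O[C@H](C(C)(C)O)C3)cc1 | intermediate
11 | 1-[(2S)-2-(2-hydroxypropan-2-yl)-4,6-bis(methoxymethoxy)-2,3-dihydro-1-benzofuran-7-yl]-3-(4-methoxyphenyl)propan-1-one | COc1ccc(CCC(=O)c2c(OCOC)cc(OCOC)c3c2O[C@H](C(C)(C)O)C3)cc1 | intermediate
12 | 1-[(2S)-4,6-dihydroxy-2-(2-hydroxypropan-2-yl)-2,3-dihydro-1-benzofuran-7-yl]-3-(4-methoxyphenyl)propan-1-one | COc1ccc(CCC(=O)c2c(O)cc(O)c3c2O[C@H](C(C)(C)O)C3)cc1 | intermediate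
13 | 1-[(2S)-4,6-dihydroxy-2-(2-hydroxypropan-2-yl)-5-(3-methylbut-2-en-1-yl)-2,3-dihydro-1-benzofuran-7-yl]-3-(4-methoxyphenyl)propan-1-one | COc1ccc(CCC(=O)c2c(O)c(CC=C(C)C)c(O)c3c2O[C@H](C(C)(C)O)C3)cc1 | target

Total step count: 9
Longest linear sequence: 9 steps (1 → 13; acid chloride 6 is purchased)

**Steps most likely to fail**

Step 7. The lithium ester enolate may fragment to a ketene and the aryloxide before it attacks the hindered methyl ester, and the freed aryloxide would then close onto the epoxide without the side chain. In the alkaline stage the lactone may open slowly, so that retro-Claisen (acid) cleavage or hydrolysis of the epoxide competes. The fallback sets out from 8 and comes back at 11, and forms the same CH2–C(=O) bond by carbonyl addition. K2CO3 in MeOH should cleave the aryl ester and let the phenoxide close onto the epoxide, giving methyl (2S)-2-(2-hydroxypropan-2-yl)-4,6-bis(methoxymethoxy)-2,3-dihydro-1-benzofuran-7-carboxylate F1. LiAlH4 in THF should reduce it to 2-[(2S)-7-(hydroxymethyl)-4,6-bis(methoxymethoxy)-2,3-dihydro-1-benzofuran-2-yl]propan-2-ol F2, and MnO2 in CH2Cl2 should oxidise the benzylic alcohol to (2S)-2-(2-hydroxypropan-2-yl)-4,6-bis(methoxymethoxy)-2,3-dihydro-1-benzofuran-7-carbaldehyde F3. Addition of 2-(4-methoxyphenyl)ethylmagnesium bromide F4 (from purchased 1-(2-bromoethyl)-4-methoxybenzene and Mg in THF, 2.2 equiv because of the free tertiary OH) should give 1-[(2S)-2-(2-hydroxypropan-2-yl)-4,6-bis(methoxymethoxy)-2,3-dihydro-1-benzofuran-7-yl]-3-(4-methoxyphenyl)propan-1-ol F5 as both carbinol epimers. Dess–Martin oxidation of the secondary alcohol should then give 11.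

Step 9. O-alkylation and a second C-alkylation at C-5 (dearomatisation) may compete with the single C-alkylation wanted. The fallback sets out from 11 and comes back at 13, and replaces phenoxide alkylation by a cross-coupling. NBS in MeCN at 0 °C should brominate the only free, strongly activated ring position to give 1-[(2S)-5-bromo-2-(2-hydroxypropan-2-yl)-4,6-bis(methoxymethoxy)-2,3-dihydro-1-benzofuran-7-yl]-3-(4-methoxyphenyl)propan-1-one F6. Stille coupling with tributyl(3-methylbut-2-en-1-yl)stannane (Pd(PPh3)4, CsF, DMF, 90 °C) should give 1-[(2S)-2-(2-hydroxypropan-2-yl)-4,6-bis(methoxymethoxy)-5-(3-methylbut-2-en-1-yl)-2,3-dihydro-1-benzofuran-7-yl]-3-(4-methoxyphenyl)propan-1-one F7. Removal of the MOM groups as in step 8 should then give 13.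

Step 6. The aryl ester may be hydrolysed under the basic epoxidation conditions, which would release the phenol too early and lose the tether. The fallback sets out from 5 and comes back at 8, and epoxidises before the ester is made. TBSOTf and 2,6-lutidine should give methyl 2-{[tert-butyl(dimethyl)silyl]oxy}-4,6-bis(methoxymethoxy)-3-(3-methylbut-2-en-1-yl)benzoate F8. Shi epoxidation as in step 6 should give methyl 2-{[tert-butyl(dimethyl)silyl]oxy}-3-{[(2R)-3,3-dimethyloxiran-2-yl]methyl}-4,6-bis(methoxymethoxy)benzoate F9. Fluoride-induced desilylative acylation (CsF, acid chloride 6, MeCN, −40 °C) should then trap the phenoxide as the ester before it can attack the epoxide, giving 8.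

Further compounds
F1 | step 7 | methyl (2S)-2-(2-hydroxypropan-2-yl)-4,6-bis(methoxymethoxy)-2,3-dihydro-1-benzofuran-7-carboxylate | COC(=O)c1c(OCOC)cc(OCOC)c2c1O[C@H](C(C)(C)O)C2
F2 | step 7 | 2-[(2S)-7-(hydroxymethyl)-4,6-bis(methoxymethoxy)-2,3-dihydro-1-benzofuran-2-yl]propan-2-ol | OCc1c(OCOC)cc(OCOC)c2c1O[C@H](C(C)(C)O)C2
F3 | step 7 | (2S)-2-(2-hydroxypropan-2-yl)-4,6-bis(methoxymethoxy)-2,3-dihydro-1-benzofuran-7-carbaldehyde | O=Cc1c(OCOC)cc(OCOC)c2c1O[C@H](C(C)(C)O)C2
F4 | step 7 | 2-(4-methoxyphenyl)ethylmagnesium bromide | COc1ccc(CC[Mg]Br)cc1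
F5 | step 7 | 1-[(2S)-2-(2-hydroxypropan-2-yl)-4,6-bis(methoxymethoxy)-2,3-dihydro-1-benzofuran-7-yl]-3-(4-methoxyphenyl)propan-1-ol | COc1ccc(CCC(O)c2c(OCOC)cc(OCOC)c3c2O[C@H](C(C)(C)O)C3)cc1
F6 | step 9 | 1-[(2S)-5-bromo-2-(2-hydroxypropan-2-yl)-4,6-bis(methoxymethoxy)-2,3-dihydro-1-benzofuran-7-yl]-3-(4-methoxyphenyl)propan-1-one | COc1ccc(CCC(=O)c2c(OCOC)c(Br)c(OCOC)c3c2O[C@H](C(C)(C)O)C3)cc1
F7 | step 9 | 1-[(2S)-2-(2-hydroxypropan-2-yl)-4,6-bis(methoxymethoxy)-5-(3-methylbut-2-en-1-yl)-2,3-dihydro-1-benzofuran-7-yl]-3-(4-methoxyphenyl)propan-1-one | COc1ccc(CCC(=O)c2c(OCOC)c(CC=C(C)C)c(OCOC)c3c2O[C@H](C(C)(C)O)C3)cc1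
F8 | step 6 | methyl 2-{[tert-butyl(dimethyl)silyl]oxy}-4,6-bis(methoxymethoxy)-3-(3-methylbut-2-en-1-yl)benzoate | COC(=O)c1c(O[Si](C)(C)C(C)(C)C)c(CC=C(C)C)c(OCOC)cc1OCOC
F9 | step 6 | methyl 2-{[tert-butyl(dimethyl)silyl]oxy}-3-{[(2R)-3,3-dimethyloxiran-2-yl]methyl}-4,6-bis(methoxymethoxy)benzoate | COC(=O)c1c(O[Si](C)(C)C(C)(C)C)c(C[C@H]2OC2(C)C)c(OCOC)cc1OCOC
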